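## The problem

Digriseophene A (12) is an achiral, symmetric dimer in which two identical benzophenone halves are joined by one CH2 group. Ring A of each half is a phloroglucinol-type ring (C1 ketone, C2 and C6 OH, C3 bridge, C4 OCH3, C5 H), and ring B is an orcinol-type ring bonded to the ketone through C1' (C2' OCH3, C4' OH, C6' CH3). There is no stereocentre, so the task is constitutional: of the five ring oxygens per half, two must end as methyl ethers (C4, C2') and three as free hydroxyls (C2, C6, C4'). The ketone carbon lies between four ortho substituents, which makes bond formation at that carbon (Friedel–Crafts acylation, aryl-metal addition to a hindered acyl group) the weak point of a conventional benzophenone synthesis. The free polyphenol is fragile: the rings are easily oxidised, the diarylmethane bridge can scramble in hot alkali or strong acid, a 2-hydroxy-2'-methoxybenzophenone can close to a xanthone in hot base, and C5 stays nucleophilic, so the bridge must be built without over-condensation. The enabling feature is that C2'(O)–C3'–C4'(O)–C5'–C6'(CH3) of ring B are the five ring carbons of triacetic acid lactone (6) with oxygens and methyl already in place, while C1' can be the methyl carbon of an acetyl group already on ring A. Ring B can therefore be grown on an acetophenone by a five-plus-one annulation in which both new C–C bonds are made at an unhindered carbon and the pyran ring oxygen and the 4-alkoxy group deliver the C2' and C4' oxygens in differentiated form.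

## Retrosynthesis

**12 from 11.** The last cut removes six O-benzyl groups, four on ring A oxygens and two on the C4' oxygens. One protecting group for all hydroxyls that must end free allows a single neutral hydrogenolysis as the final step, so the free polyphenol never meets acid or base. Acetal protection of ring A would need a separate acidic step and would be exposed to the Lewis-acidic conditions of the annulation. The forward reaction must leave the twisted diaryl ketone and the bridge untouched.

**11 from 10.** The two C2'–OCH3 bonds are cut. In 10 the C2' hydroxyls are the only free hydroxyls, so no selectivity problem arises. The forward reaction is the alkylation of a chelated phenol.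

**10 from 5 and 8, through 9.** In both B rings the bonds C1'–C2' and C1'–C6' are cut. This is preferred to cutting either bond at the ketone carbon, which would require two acylations at a tetra-ortho-substituted centre. The precursors are much simpler: bis(silyl enol ether) 5 holds the whole ring A dimer with the ketone carbon in place, and pyrylium salt 8 holds five carbons of ring B. The forward reaction must deliver carbon–carbon bond formation at C2 of 8 twice (giving bis(pyran-2-ylidene) 9), then a base-induced ring opening and reclosure that keeps the pyran oxygen on C2' and carries the 4-benzyloxy group through.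

**8 from 7 from 6.** The O–CH3 bond at C2 of the cation and the O-benzyl bond at C4 are cut, leading back to triacetic acid lactone 6. The forward reactions are O-alkylation of a vinylogous acid and O-methylation of a lactone carbonyl to an aromatic cation. The 4-substituent must be benzyl and not methyl, because only a removable group at C4' lets the C2' oxygen be the one that is methylated.

**5 from 4 from 3.** The two O–Si bonds and the four ring A O-benzyl bonds are cut. The acetyl groups of 3 already contain C1', so no carboxyl-level core and no organometallic addition are needed. A tert-butyldimethylsilyl enol ether is chosen over a trimethylsilyl one because it can be handled and purified.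

**3 from 2 and 1.** One aryl–CH2 bond is cut, giving acetophenone 1 as the nucleophile and Mannich base 2 as a latent ortho-quinone methide. Cutting both aryl–CH2 bonds at once, to two molecules of 1 and a free one-carbon electrophile, would leave the extent of condensation to stoichiometry alone. With 2 the electrophile is a defined, isolable compound that can be released slowly into an excess of 1. C3 and C5 of 1 are equivalent, so the bridge can form in only one way, and because both rings are the same, any transfer of the aminomethyl group between rings is degenerate.

**2 from 1.** The C3–CH2 bond is cut. The forward reaction is a phenolic Mannich aminomethylation with a preformed methyleneiminium salt, kept limiting so that only one of the two equivalent ring positions reacts.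

## Roads not taken

Alternative 1: double Danheiser benzannulation. The cut runs through ring A. Each ring is divided into a vinylketene from cyclobutenone A3 and the two alkyne carbons of an ynol ether, the two ynol ethers being tied through the future bridge carbon in skipped diyne A2. On heating, A2 and two equivalents of A3 should give bis-phenol A1 by 4π opening, [2+2] addition, 4π opening and 6π closure.
- Merits: the bridge is installed with no possibility of over-condensation, and the three ring A oxygens emerge differentiated in one operation. In both respects this is better than the chosen plan, which needs two steps (1 and 2) and an excess of 1 to build the bridge cleanly and spends step 3 on protection.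
- Weak points: A2 has a doubly propargylic CH2 between two ynol ethers and should isomerise or polymerise readily. A2 and A3 each need several steps.
- Decisive objection: A1 contains neither the ketone nor ring B. The two tetra-ortho-substituted aryl–CO–aryl bonds would still have to be made by acylating A1 between its OH and OBn groups, in competition with the site between OCH3 and OBn, with a ring B acyl donor that would have to be made separately. The key step is spent on the ring that the chosen plan takes ready-made from 1.

Alternative 2: pyranone-to-phloroglucinol Claisen recyclisation. The cut is in ring A, between the aroyl-bearing carbon C1 and a neighbouring hydroxyl-bearing carbon. The precursor is the methylene-bridged bis(4-methoxy-2-pyranone) A5, whose side chains already contain ring B. A magnesium alkoxide in methanol would open both lactones to methyl esters, and the doubly activated CH2 of each side chain would close onto its ester to give A4, one hydrogenolysis from 12.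
- Merits: the step is biomimetic, ring A needs no protecting groups, and the C4 methoxy group comes directly from the pyranone. The endgame is one step against two in the chosen plan, which is a real advantage.
- Weak points: A5 is hardly simpler than the target. Ring B must be made beforehand and joined to a pyranone 6-methyl anion by acylation with a di-ortho-substituted benzoyl unit, the kind of hindered acylation the chosen plan avoids. Bridging at C3 is reliable for 4-hydroxypyranones, so O-methylation would have to follow and would divide between the 2- and 4-oxygens. In the key step the opened chain can close by aldol as well as by Claisen pathways.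
- Comparison: the chosen plan builds ring B from 6 in the key step in place of a separate aromatic synthesis, which outweighs the extra endgame step.

Alternative 3: ring B aromatised late. The cut is the bond between the ketone carbon and C1'. The kinetic lithium enolate of vinylogous ester A7 would be C-acylated at its α' carbon by both acyl imidazolide groups of core A8 to give bis(β-diketone) A6, followed by dehydrogenation to the aromatic ring.
- Merits: C-acylation of vinylogous ester enolates is conservative chemistry, arguably better precedented than the pyrylium ring transformation. The two ring B oxygens emerge differentiated, as in the chosen plan.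
- Weak points: the new bond is made at a carbonyl carbon flanked by two ortho alkoxy groups, using an enolate carbon next to the methyl-bearing centre, and this must happen twice. The product is more acidic than the enolate and consumes a second equivalent. O-acylation competes. A separate oxidation must then aromatise two rings in the presence of electron-rich arenes and a doubly benzylic bridge CH2. Two stereocentres are made only to be erased, and a carboxyl-level core needs more steps than the acetyl core 4.
- Comparison: the chosen plan forms its bonds at a terminal enol ether carbon away from the crowded ring and gives the aromatic ring directly, at the price of a less familiar key reaction.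

Key step: step 7

Assumption: acetophenone 1 is treated as a catalogue compound. The exocyclic double bonds of 9 are drawn Z; either geometry should converge on 10.

## Route

Step 1
Reactants: 1 1-(2,6-dihydroxy-4-methoxyphenyl)ethan-1-one
Product: 2 1-{3-[(dimethylamino)methyl]-2,6-dihydroxy-4-methoxyphenyl}ethan-1-one
Conditions: dimethylmethylideneammonium iodide (0.95 equiv, in portions), Et3N (1.0 equiv), CH2Cl2, 0 °C to rt
Reagents that add atoms: dimethylmethylideneammonium iodide (Eschenmoser's salt), C=[N+](C)C.[I-]
Why: Phenolic Mannich reaction with a preformed iminium salt; the phenoxide of 1 attacks the methyleneiminium carbon through C3, which is equivalent to C5, and keeping the salt slightly limiting should hold back double aminomethylation, while any unreacted 1 is simply the partner of step 2.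

Step 2
Reactants: 2 1-{3-[(dimethylamino)methyl]-2,6-dihydroxy-4-methoxyphenyl}ethan-1-one; 1 1-(2,6-dihydroxy-4-methoxyphenyl)ethan-1-one
Product: 3 bis(3-acetyl-2,4-dihydroxy-6-methoxyphenyl)methane
Conditions: 2 added in portions to 1 (2.5 equiv), 1,4-dioxane, 100 °C, N2 sweep; excess 1 recovered
Reagents that add atoms: none
Why: Thermal loss of dimethylamine from the ortho-hydroxybenzylamine gives an ortho-quinone methide, which is captured through C3 of 1 by conjugate addition (the Mannich-base route to methylene-bridged acylphloroglucinols); both rings are the same, so transfer of the aminomethyl group between rings cannot give a second product, and the excess of 1 should outcompete 2 and 3 as traps.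

Step 3
Reactants: 3 bis(3-acetyl-2,4-dihydroxy-6-methoxyphenyl)methane
Product: 4 bis[3-acetyl-2,4-bis(benzyloxy)-6-methoxyphenyl]methane
Conditions: BnBr (6 equiv), K2CO3, DMF, 60 °C
Reagents that add atoms: benzyl bromide, BrCc1ccccc1
Why: Williamson ether synthesis; in DMF the potassium phenoxides should react at oxygen, and warming is needed only for the second, carbonyl-chelated hydroxyl of each ring.

Step 4
Reactants: 4 bis[3-acetyl-2,4-bis(benzyloxy)-6-methoxyphenyl]methane
Product: 5 bis{2,4-bis(benzyloxy)-3-[1-(tert-butyldimethylsilyloxy)ethenyl]-6-methoxyphenyl}methane
Conditions: TBSOTf (3 equiv), Et3N, CH2Cl2, 0 °C to rt; filtration through basic alumina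
Reagents that add atoms: tert-butyldimethylsilyl trifluoromethanesulfonate, CC(C)(C)[Si](C)(C)OS(=O)(=O)C(F)(F)F
Why: Soft enolisation (silyl triflate activation of the carbonyl, deprotonation by the amine); the acetyl CH3 is the only enolisable position, and the tert-butyldimethylsilyl enol ether should be robust enough to purify.

Step 5
Reactants: 6 4-hydroxy-6-methyl-2H-pyran-2-one (triacetic acid lactone)
Product: 7 4-(benzyloxy)-6-methyl-2H-pyran-2-one
Conditions: BnBr, K2CO3, DMF, rt to 50 °C
Reagents that add atoms: benzyl bromide, BrCc1ccccc1
Why: O-Alkylation of a vinylogous acid; the 4-oxygen of the pyranone anion is the most nucleophilic site, so the 4-alkoxy-2-pyranone should be the main product, separable by crystallisation from minor C3-benzylated material.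

Step 6
Reactants: 7 4-(benzyloxy)-6-methyl-2H-pyran-2-one
Product: 8 4-(benzyloxy)-2-methoxy-6-methylpyrylium tetrafluoroborate
Conditions: Me3OBF4 (1.1 equiv), CH2Cl2, rt, under Ar; precipitation with Et2O, used at once
Reagents that add atoms: trimethyloxonium tetrafluoroborate, C[O+](C)C.F[B-](F)(F)F
Why: Meerwein O-methylation of the lactone carbonyl, the most nucleophilic oxygen because the product is an aromatic pyrylium cation stabilised by two alkoxy groups.

Step 7
Reactants: 5 bis{2,4-bis(benzyloxy)-3-[1-(tert-butyldimethylsilyloxy)ethenyl]-6-methoxyphenyl}methane; 8 4-(benzyloxy)-2-methoxy-6-methylpyrylium tetrafluoroborate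
Product: 10 bis{2,4-bis(benzyloxy)-3-[4-(benzyloxy)-2-hydroxy-6-methylbenzoyl]-6-methoxyphenyl}methane, via bis(pyran-2-ylidene) diketone 9 (not isolated)
Conditions: 8 (2.4 equiv), 2,6-di-tert-butyl-4-methylpyridine (2.5 equiv), MeCN/CH2Cl2, −40 to 0 °C; then Mg(OMe)2 (6 equiv), MeOH, 0 to 50 °C; aq. NH4Cl work-up
Reagents that add atoms: none
Why: Each enol ether carbon adds to C2 of a pyrylium cation (Mukaiyama-type addition of a silyl enol ether to an oxocarbenium-like carbon), the silyl group passes to the geminal methoxy oxygen and leaves as the methyl silyl ether, and the hindered pyridine takes the acidic phenacyl proton, which gives the 2-(aroylmethylene)-2H-pyran units of 9. Methoxide from Mg(OMe)2 then adds at C6 of each pyran, the acetal-type end of the vinylogous ester, and 6π-electrocyclic opening of the resulting 2H-pyran breaks C6–O1, so the former ring oxygen stays on C2 as the future C2' hydroxyl. The magnesium-chelated β-diketonate carbon C1' closes onto C6 (a 6-endo-trig addition–elimination at the enol ether carbon, equivalent to a 6-exo-trig aldol if the C6 enol ether is first hydrolysed to the methyl ketone) and loss of methanol aromatises ring B, so that C1'–C2' and C1'–C6' are both in place. The closest known reaction type is the base-induced ring transformation of pyran-2-ylidenes, made from carbanions and 2-alkoxypyrylium salts, into resorcinols; additions of silyl enol ethers to pyrylium and benzopyrylium salts are likewise established. No stereocentre is formed. The step needs attack at C2 and not at C4, C6 or the acidic 6-methyl protons: the nucleophile is neutral and non-basic, the medium is buffered, and C2, bonded to two oxygens, is the most electron-poor ring carbon. In the base stage only C1' should act as the nucleophile because the C6 methyl is held in an enol ether, and the benzyloxy group at C4 is carried through unchanged, which leaves the C2' oxygen free and the C4' oxygen benzylated.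

Step 8
Reactants: 10 bis{2,4-bis(benzyloxy)-3-[4-(benzyloxy)-2-hydroxy-6-methylbenzoyl]-6-methoxyphenyl}methane
Product: 11 bis{2,4-bis(benzyloxy)-3-[4-(benzyloxy)-2-methoxy-6-methylbenzoyl]-6-methoxyphenyl}methane
Conditions: MeI (excess), Cs2CO3, DMF, rt to 40 °C
Reagents that add atoms: iodomethane, CI
Why: Williamson O-methylation; the two chelated C2' hydroxyls are the only acidic groups left, and the caesium phenoxide in DMF should overcome the hydrogen bond to the ketone.

Step 9
Reactants: 11 bis{2,4-bis(benzyloxy)-3-[4-(benzyloxy)-2-methoxy-6-methylbenzoyl]-6-methoxyphenyl}methane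
Product: 12 digriseophene A, bis[2,4-dihydroxy-3-(4-hydroxy-2-methoxy-6-methylbenzoyl)-6-methoxyphenyl]methane
Conditions: H2 (1 atm), 10% Pd/C, EtOAc/MeOH, rt
Reagents that add atoms: none
Why: Catalytic hydrogenolysis of six aryl benzyl ethers under neutral conditions; the tetra-ortho-substituted, twisted diaryl ketone and the diarylmethane bridge are not expected to be reduced at ambient pressure.

## Compound list

1 | 1-(2,6-dihydroxy-4-methoxyphenyl)ethan-1-one | CC(=O)c1c(O)cc(OC)cc1O | starting material
2 | 1-{3-[(dimethylamino)methyl]-2,6-dihydroxy-4-methoxyphenyl}ethan-1-one | CC(=O)c1c(O)cc(OC)c(CN(C)C)c1O | intermediate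
3 | bis(3-acetyl-2,4-dihydroxy-6-methoxyphenyl)methane | CC(=O)c1c(O)cc(OC)c(Cc2c(OC)cc(O)c(C(C)=O)c2O)c1O | intermediate
4 | bis[3-acetyl-2,4-bis(benzyloxy)-6-methoxyphenyl]methane | CC(=O)c1c(OCc2ccccc2)cc(OC)c(Cc2c(OC)cc(OCc3ccccc3)c(C(C)=O)c2OCc2ccccc2)c1OCc1ccccc1 | intermediate
5 | bis{2,4-bis(benzyloxy)-3-[1-(tert-butyldimethylsilyloxy)ethenyl]-6-methoxyphenyl}methane | C=C(O[Si](C)(C)C(C)(C)C)c1c(OCc2ccccc2)cc(OC)c(Cc2c(OC)cc(OCc3ccccc3)c(C(=C)O[Si](C)(C)C(C)(C)C)c2OCc2ccccc2)c1OCc1ccccc1 | intermediate
6 | 4-hydroxy-6-methyl-2H-pyran-2-one (triacetic acid lactone) | CC1=CC(O)=CC(=O)O1 | starting material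
7 | 4-(benzyloxy)-6-methyl-2H-pyran-2-one | CC1=CC(OCc2ccccc2)=CC(=O)O1 | intermediate
8 | 4-(benzyloxy)-2-methoxy-6-methylpyrylium tetrafluoroborate | COc1cc(OCc2ccccc2)cc(C)[o+]1.F[B-](F)(F)F | intermediate
9 | bis{2,4-bis(benzyloxy)-3-[(2Z)-2-(4-benzyloxy-6-methyl-2H-pyran-2-ylidene)acetyl]-6-methoxyphenyl}methane | O=C(/C=C1\OC(C)=CC(OCc2ccccc2)=C1)c1c(OCc2ccccc2)cc(OC)c(Cc2c(OC)cc(OCc3ccccc3)c(C(=O)/C=C3\OC(C)=CC(OCc4ccccc4)=C3)c2OCc2ccccc2)c1OCc1ccccc1 | intermediate (not isolated)
10 | bis{2,4-bis(benzyloxy)-3-[4-(benzyloxy)-2-hydroxy-6-methylbenzoyl]-6-methoxyphenyl}methane | Cc1cc(OCc2ccccc2)cc(O)c1C(=O)c1c(OCc2ccccc2)cc(OC)c(Cc2c(OC)cc(OCc3ccccc3)c(C(=O)c3c(C)cc(OCc4ccccc4)cc3O)c2OCc2ccccc2)c1OCc1ccccc1 | intermediate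
11 | bis{2,4-bis(benzyloxy)-3-[4-(benzyloxy)-2-methoxy-6-methylbenzoyl]-6-methoxyphenyl}methane | Cc1cc(OCc2ccccc2)cc(OC)c1C(=O)c1c(OCc2ccccc2)cc(OC)c(Cc2c(OC)cc(OCc3ccccc3)c(C(=O)c3c(C)cc(OCc4ccccc4)cc3OC)c2OCc2ccccc2)c1OCc1ccccc1 | intermediate
12 | digriseophene A, bis[2,4-dihydroxy-3-(4-hydroxy-2-methoxy-6-methylbenzoyl)-6-methoxyphenyl]methane | COc1cc(O)c(C(=O)c2c(C)cc(O)cc2OC)c(O)c1Cc1c(OC)cc(O)c(C(=O)c2c(C)cc(O)cc2OC)c1O | target

## Step count and risks

Total: 9 steps. Longest linear sequence: 7 steps (steps 1, 2, 3, 4, 7, 8, 9, from 1 to 12); the pyrylium branch (steps 5 and 6) is 2 steps.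

**Step 7 (key step).** Three processes are most likely to interfere.
- The cation is stabilised by two alkoxy groups, so the twofold addition of a neutral enol ether may be slow and stop at the mono-adduct.
- Addition may occur at C4 with loss of benzyl alcohol, or the cation may transfer its benzyl group if warmed.
- In the base stage methoxide may exchange the C4 benzyloxy group by addition–elimination, which would erase the differentiation of the two ring B oxygens.

One leak is harmless: if methoxide adds at C2 and not C6, the methoxy group is retained and the C2' methyl ether forms directly, which step 8 would carry on to 11 in any case.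

The fallback changes the nucleophile class and separates the two operations. It sets out from 4 and 8 and returns at 10. Ketone 4 is converted with LiN(SiMe3)2 in THF at −78 °C into the dilithium bis(enolate) of 4, bis{2,4-bis(benzyloxy)-3-[1-(lithiooxy)ethenyl]-6-methoxyphenyl}methane F1, the carbanion mode in which this pyrylium chemistry is established. F1 is added to a suspension of 8 in THF, and 9 is isolated. In a second flask, aqueous KOH in dioxane adds hydroxide at C6 of each pyran ring of 9, the rings open, and the chains reclose by aldol condensation to 10. No methoxide is present, so no exchange can occur.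

**Step 2.** The ortho-quinone methide released from 2 may be trapped by a second molecule of 2 or by product 3, both of which keep a free, nucleophilic C5 position. Loss of dimethylamine from the hydrogen-bonded Mannich base may also need temperatures at which these condensations become competitive. The fallback dispenses with the amine-based electrophile. It sets out from 1 and returns at 3. Acetophenone 1, in large excess and recovered afterwards, is treated with aqueous formaldehyde (0.3 equiv) and KOH in water/methanol at 0 °C to room temperature, then acidified. The hydroxymethyl compound 1-[2,6-dihydroxy-3-(hydroxymethyl)-4-methoxyphenyl]ethan-1-one F2 forms in the flask, loses hydroxide at room temperature and is captured by the phenoxide of 1 to give 3. No heating is needed, and the ratio of the partners alone decides how far the condensation goes.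

**Step 6.** The 4-benzyloxypyrylium cation is a latent benzyl donor and is moisture sensitive. Loss of the benzyl group, or hydrolysis back to 7, may occur during formation or handling. The fallback replaces benzyl with a group that ionises far less readily. It sets out from 6 and returns at 12.
- 6 is alkylated with 4-(trifluoromethyl)benzyl bromide (K2CO3, DMF) to 6-methyl-4-{[4-(trifluoromethyl)benzyl]oxy}-2H-pyran-2-one F3.
- Me3OBF4 gives 2-methoxy-6-methyl-4-{[4-(trifluoromethyl)benzyl]oxy}pyrylium tetrafluoroborate F4.
- The conditions of step 7 with 5 give bis{2,4-bis(benzyloxy)-3-[2-hydroxy-6-methyl-4-{[4-(trifluoromethyl)benzyl]oxy}benzoyl]-6-methoxyphenyl}methane F5.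
- The conditions of step 8 give bis{2,4-bis(benzyloxy)-3-[2-methoxy-6-methyl-4-{[4-(trifluoromethyl)benzyl]oxy}benzoyl]-6-methoxyphenyl}methane F6.
- Hydrogenolysis over Pd(OH)2/C removes all six benzylic groups to give 12.

**Step 9.** Hydrogenolysis of six ethers may stall at partly benzylated stages, and forcing it risks reduction of the diaryl ketone. The fallback is a Lewis-acid debenzylation. It sets out from 11 and returns at 12 directly: BCl3 with pentamethylbenzene as benzyl cation scavenger, CH2Cl2, −78 °C. The temperature is kept low to spare the C2' methyl ethers next to the ketone. It makes no new compound (F0).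

## Further compounds

F1 | step 7 | dilithium bis(enolate) of 4, bis{2,4-bis(benzyloxy)-3-[1-(lithiooxy)ethenyl]-6-methoxyphenyl}methane | C=C(O[Li])c1c(OCc2ccccc2)cc(OC)c(Cc2c(OC)cc(OCc3ccccc3)c(C(=C)O[Li])c2OCc2ccccc2)c1OCc1ccccc1
F2 | step 2 | 1-[2,6-dihydroxy-3-(hydroxymethyl)-4-methoxyphenyl]ethan-1-one | CC(=O)c1c(O)cc(OC)c(CO)c1O
F3 | step 6 | 6-methyl-4-{[4-(trifluoromethyl)benzyl]oxy}-2H-pyran-2-one | CC1=CC(OCc2ccc(C(F)(F)F)cc2)=CC(=O)O1
F4 | step 6 | 2-methoxy-6-methyl-4-{[4-(trifluoromethyl)benzyl]oxy}pyrylium tetrafluoroborate | COc1cc(OCc2ccc(C(F)(F)F)cc2)cc(C)[o+]1.F[B-](F)(F)F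
F5 | step 6 | bis{2,4-bis(benzyloxy)-3-[2-hydroxy-6-methyl-4-{[4-(trifluoromethyl)benzyl]oxy}benzoyl]-6-methoxyphenyl}methane | Cc1cc(OCc2ccc(C(F)(F)F)cc2)cc(O)c1C(=O)c1c(OCc2ccccc2)cc(OC)c(Cc2c(OC)cc(OCc3ccccc3)c(C(=O)c3c(C)cc(OCc4ccc(C(F)(F)F)cc4)cc3O)c2OCc2ccccc2)c1OCc1ccccc1
F6 | step 6 | bis{2,4-bis(benzyloxy)-3-[2-methoxy-6-methyl-4-{[4-(trifluoromethyl)benzyl]oxy}benzoyl]-6-methoxyphenyl}methane | Cc1cc(OCc2ccc(C(F)(F)F)cc2)cc(OC)c1C(=O)c1c(OCc2ccccc2)cc(OC)c(Cc2c(OC)cc(OCc3ccccc3)c(C(=O)c3c(C)cc(OCc4ccc(C(F)(F)F)cc4)cc3OC)c2OCc2ccccc2)c1OCc1ccccc1
F0 | step 9 | none | none
A1 | alternative 1 | bis[4-(benzyloxy)-2-hydroxy-6-methoxyphenyl]methane | COc1cc(OCc2ccccc2)cc(O)c1Cc1c(OC)cc(OCc2ccccc2)cc1O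
A2 | alternative 1 | 1,5-dimethoxypenta-1,4-diyne | COC#CCC#COC
A3 | alternative 1 | 3-(benzyloxy)cyclobut-2-en-1-one | O=C1CC(OCc2ccccc2)=C1
A4 | alternative 2 | 4',4'-di-O-benzyl digriseophene A | COc1cc(O)c(C(=O)c2c(C)cc(OCc3ccccc3)cc2OC)c(O)c1Cc1c(OC)cc(O)c(C(=O)c2c(C)cc(OCc3ccccc3)cc2OC)c1O
A5 | alternative 2 | 3,3'-methylenebis{6-[2-(4-benzyloxy-2-methoxy-6-methylphenyl)-2-oxoethyl]-4-methoxy-2H-pyran-2-one} | COC1=C(CC2=C(OC)C=C(CC(=O)c3c(C)cc(OCc4ccccc4)cc3OC)OC2=O)C(=O)OC(CC(=O)c2c(C)cc(OCc3ccccc3)cc2OC)=C1
A6 | alternative 3 | bis{3-[(4-benzyloxy-2-hydroxy-6-methylcyclohexa-1,3-dien-1-yl)carbonyl]-6-methoxy-2,4-bis(methoxymethoxy)phenyl}methane (enol form, one diastereomer drawn) | COc1cc(OCOC)c(C(=O)C2=C(O)C=C(OCc3ccccc3)C[C@@H]2C)c(OCOC)c1Cc1c(OC)cc(OCOC)c(C(=O)C2=C(O)C=C(OCc3ccccc3)C[C@@H]2C)c1OCOC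
A7 | alternative 3 | 3-(benzyloxy)-5-methylcyclohex-2-en-1-one (racemic) | CC1CC(=O)C=C(OCc2ccccc2)C1
A8 | alternative 3 | bis[3-(1H-imidazol-1-ylcarbonyl)-6-methoxy-2,4-bis(methoxymethoxy)phenyl]methane | COc1cc(OCOC)c(C(=O)n2ccnc2)c(OCOC)c1Cc1c(OC)cc(OCOC)c(C(=O)n2ccnc2)c1OCOC
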